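## The problem

The target is a C25 terpenoid built on a trans-fused decalin. The decalin is numbered as in the labdanes, and the chain carbons C11–C16 are counted outward from C9. Ring A (C1–C5, C10) is saturated and carries the gem-dimethyl carbon C4. Ring B (C5–C10) holds a tetrasubstituted C8=C9 alkene with a methyl group on C8 and the side chain on C9.

There are only two stereocentres, the ring-fusion methine C5 (S) and the adjacent quaternary, methyl-bearing C10 (S). Being contiguous, one can direct the other, but nothing else in the molecule can direct either, so the absolute configuration must come from a catalyst, the chiral pool or a resolution.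

The side chain is a stereodefined unit of its own: a two-carbon tether (C11–C12), a trisubstituted 13E alkene with the hydroxymethyl group cis to H-14, a 15E alkene, and a butenolide joined through its C4. The butenolide is the most fragile part (acidic γ-methylene, Michael acceptor, reduced by the hydride reagents needed for the allylic alcohol). The conjugated triene and the primary allylic alcohol are sensitive to acid and light, and the C8=C9 alkene migrates under strong acid.

C9 is the most hindered carbon of the bicycle (flanked by quaternary C10 and substituted C8) and also the point of chain attachment, so that bond has to be made on an sp2 carbon. The feature that opens the route is that C10 and C5 are α and β to C9. With a ketone at C9 in a six-membered ring B precursor, C5 is the β-carbon of an enone and C10 its α-carbon. The C4–C5 bond can then be made by conjugate addition and the C1–C10 bond by alkylation of the same enolate. The C9 carbonyl later becomes the C8=C9 alkene and the C9–C11 coupling site through its enol triflate.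

## Retrosynthesis

**C16–butenolide bond.** The last bond made is the sp2–sp2 bond between C16 and C4 of the butenolide: 26 is cut into dienylstannane 24 and 4-bromofuran-2(5H)-one 25 (Stille coupling). This cut is preferred to C14–C15 or to an olefination at C15=C16 because the lactone arrives in the final step under neutral conditions, after every basic or hydridic operation. In addition 25 is purchasable, whereas the neighbouring cuts need a vinyl-substituted butenolide that must be made and handled. 24 is simpler by the whole heterocycle. The forward reaction must keep both alkene geometries and tolerate the free allylic alcohol.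

**C13=C14 bond.** 24 is the reduction product of ester 23, which is cut at C13=C14 into the ester-stabilised ylide 18 and the three-carbon aldehyde 22 (Wittig reaction). The ylide carbon becomes C13, its ester the hydroxymethyl carbon, and the aldehyde carbon C14. An α-substituted stabilised ylide places the ester trans to the aldehyde residue, which is exactly the 13E arrangement. The alternatives here are a syn addition across a C13≡C14 alkyne (stereospecific, but delivery of a one-carbon unit to C13 has thin precedent) and a phosphonate olefination (shorter, but less E-selective with α-branched phosphonates). 22 already carries the 15E alkene and a tin handle on C16, so 18 contains no alkene of defined geometry. The forward reaction is asked for E selectivity and tolerance of the carbon–tin bond.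

**Activation of C13.** Ylide 18 is traced through α-bromo ester 16 to the saturated ester 14. No skeletal bond is cut. 14 holds the decalin, the C11–C13 tether and the future hydroxymethyl carbon, and has no sensitive group.

**C9–C11 bond.** 14 is cut between C9 and C11 into enol triflate 12 and the purchasable alkylzinc reagent 13, which supplies C11, C12, C13 and the ester carbon in one piece (Negishi coupling). A C11–C12 cut would need an allylic C11 electrophile prone to allylic transposition. Adding a chain nucleophile to a C9 ketone and dehydrating would give alkene mixtures. The triflate route fixes the C8=C9 alkene before the bond is made. The forward reaction is demanding: an sp2–sp3 coupling at a tetrasubstituted, neopentyl alkenyl carbon.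

**C8 methyl and the triflate.** Triflate 12 comes from ketone 10, and 10 from decalone 8 by cutting the C8–methyl bond (enolate methylation). Because C10 is quaternary, C8 is the only enolisable position of 8 and of 10. Methylation and triflate formation are therefore regiospecific, and the C8 configuration of 10 is irrelevant.

**Ring A.** Ring A of 8 is opened between C2 and C3. Hydrogenation and ring-closing metathesis, read backwards, lead through octalone 7 to the monocyclic diene 6. This is a cyclohexanone carrying on C10 a methyl and an allyl group (C1–C3) and on C5 a 2-methylbut-3-en-2-yl group (C4, its two methyl groups, and C3). Closing ring A by metathesis means the ring-forming step creates no stereocentre and cannot fail at the hindered C4. It only requires the two alkene-bearing groups to be trans, which is the ring-fusion stereochemistry itself.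

**Key disconnection.** 6 is cut at C4–C5 and C1–C10 into three purchasable components:
- 2-methylcyclohex-2-en-1-one 1 supplies C5–C10, the C10 methyl group and the C9 carbonyl.
- Prenylsilane 2 supplies C3, C4 and the gem-dimethyl groups.
- Allyl bromide 3 supplies C1–C3.

In the forward direction 2 adds through its dimethyl-substituted carbon to the β-carbon of 1. The enolate, held as silyl enol ether 4 and released as lithium enolate 5, is allylated on the methyl-bearing carbon. This cut is preferred to C5–C10 or C9–C10 disconnections because both hindered bonds next to the quaternary carbons are formed from the two most reactive positions of a simple enone, and C5 and C10 are set in one operation. The forward reaction must supply the absolute configuration at C5 (catalyst), the relative configuration at C10 (substrate) and γ-selective transfer of the prenyl group.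

**Aldehyde branch.** Aldehyde 22 comes from allylic alcohol 21, and 21 from prop-2-yn-1-ol 19 and tributylstannane 20 by cutting the C16–Sn bond (hydrostannation). This gives a three-carbon piece with the 15E geometry and the coupling handle.

## Roads not taken

**Alternative 1:** The cut is the C8=C9 double bond itself, made together with ring B by intramolecular alkyne–carbonyl metathesis. A ring A building block from (S)-α-ionone A1 would be elaborated to the alkynyl methyl ketone A2, in which C10 carries its methyl group and a silyloxybutynyl group and C5 the 3-oxobutyl chain. A Brønsted acid or a carbophilic gold catalyst would join the ketone carbon C8 to the alkyne carbon C9 through an oxetene, and ring opening would give enone A3 with the other alkyne carbon as a C11 ketone.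
- Merits: ring B and the hindered alkene, C8 methyl included, arise in one atom-economical step, and no cross-coupling at C9 is needed. In this respect it is better than the triflate/Negishi pair used here.
- Weak points: both stereocentres must exist before the key step. Placing an alkynyl group on quaternary C10 trans to the C5 chain of an ionone-derived ring is a multistep problem with its own selectivity question, and A1 is an article of commerce mainly as the racemate. Ketone–alkyne metathesis is best behaved for aryl alkynes; the dialkyl alkyne of A2 invites hydration and Conia-ene cyclisation through the methyl ketone enol. The C11 carbonyl of A3 is surplus and must be removed from a hindered, conjugated position without moving the alkene.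
- Comparison: the chosen plan uses its C9 carbonyl productively (it becomes the alkene and the coupling site) and draws both stereocentres from one step on achiral materials.

**Alternative 2:** The cut removes both rings at once: C4–C5, C9–C10 and a C8–O bond form by enzymatic cationic cyclisation. A squalene–hopene cyclase would protonate the terminal alkene of (5E,9E)-farnesylacetone A4, close rings A and B and let the ketone oxygen trap the C8 cation, giving sclareol oxide A5 as one enantiomer.
- Merits: both rings and both ring-fusion stereocentres in one step from a cheap achiral ketone, with the enzyme supplying the absolute configuration. Here the alternative is clearly ahead of the chosen plan, whose key step is untested as an enantioselective process and needs a second step to close ring A.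
- Weak points: A5 has oxygen on C8 and hydrogen on C9. The C8=C9 alkene must be generated by opening the enol ether and eliminating a tertiary alcohol, which is expected to give the 7-ene and the exocyclic 8(17)-ene beside the 8-ene. The chain of A5 ends at C13 as a masked methyl ketone, so the hydroxymethyl group and the 13E alkene would need functionalisation of that methyl group and an olefination of an unsymmetrical ketone with weak geometric control. The enzyme must be expressed and fed a geometrically pure, poorly soluble substrate.
- Comparison: in the chosen plan the alkene position is dictated by the C9 carbonyl, the tether reaches C13 at the right oxidation level for a geometry-defining Wittig reaction, and only chemical reagents are needed.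

**Alternative 3:** The cuts lie in the side chain, at C12–C13 and C14–C15. The Grignard reagent from the bicyclic homoallylic bromide A6 would be turned into an alkylcopper species that adds syn across the silyl propargyl ether A7 (alkyl to the internal carbon). The resulting alkenylcopper would be coupled, after transmetalation and under palladium catalysis, with the iodovinyl butenolide A8 to give silyl ether A9, one desilylation from the target.
- Merits: the whole side chain with both alkene geometries is assembled in one flask, and the 13E geometry follows stereospecifically from syn carbometalation. As an endgame it is shorter than the six linear steps spent here between triflate 12 and the target, and this must be conceded.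
- Weak points: it says nothing about the bicycle. A6, with both stereocentres and the C8=C9 alkene, still has to be made, most plausibly by the same C9 functionalisation as here plus two carbons. The valuable bicyclic fragment becomes a stoichiometric organometallic. The regiochemistry of carbocupration of propargylic ethers depends on solvent and O-substituent. The alkenylmetal meets an electrophile, A8, that carries a base-sensitive butenolide and needs its own synthesis.
- Comparison: the chosen plan solves the ring system and its stereocentres, never makes the decalin the organometallic partner, and introduces the butenolide as purchasable 25 under neutral conditions. If A6 were prepared from 12, this endgame could be grafted onto the present ring synthesis.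

Key step: step 1

Assumption: the hand of the catalyst in step 1 is chosen so that C3 of 4 forms with S configuration; which enantiomer of the catalyst does this must be established in the first run.

## Route

Step 1
Reactants: 1 2-methylcyclohex-2-en-1-one; 2 trimethyl(3-methylbut-2-en-1-yl)silane; 3 allyl bromide (3-bromoprop-1-ene)
Product: 6 (2S,3S)-2-allyl-2-methyl-3-(2-methylbut-3-en-2-yl)cyclohexan-1-one, via silyl enol ether 4 (not isolated), via lithium enolate 5 (not isolated)
Conditions: chiral binaphthyl-derived imidodiphosphorimidate (IDPi) acid (2 mol%), toluene, −60 °C; then THF, MeLi, 0 °C; then DMPU, 3, −78 → 0 °C (one pot)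
Reagents that add atoms: none
Why: Proposed new method: the acid precatalyst is silylated by 2 (protodesilylation), and the silylium–imidodiphosphorimidate ion pair O-silylates 1 to a silyloxyallyl cation held in the confined chiral anion; 2 attacks the β-carbon (future C5) through its dimethyl-substituted γ-carbon in an SE2' sense, forming the C4–C5 bond, and loss of the silyl cation to the anion regenerates the catalyst and leaves silyl enol ether 4 with the enolate regiochemistry fixed. The closest known reaction types are silylium-based counteranion-directed Mukaiyama–Michael additions to enones and Hosomi–Sakurai allylations of aldehydes, the triflimide-catalysed racemic conjugate allylation of enones by allylsilanes, and the stoichiometric TiCl4 conjugate addition of prenylsilane; new is the catalytic enantioselective conjugate variant on an α-methyl enone run into an enolate alkylation. MeLi cleaves the O–Si bond to give the regiodefined tetrasubstituted lithium enolate 5, which 3 allylates on carbon at the methyl-bearing position (C1–C10 bond). No ring closes in this step. C3 of the ring (C5 of the target) is set by the chiral anion through face selection on the silyloxyallyl cation (catalyst control). C2 (C10 of the target) is set by the substrate: in 5 the bulky 2-methylbut-3-en-2-yl group sits pseudoaxial to avoid allylic 1,2-strain with the 2-methyl group and blocks one face, so 3 enters anti and the allyl and dimethylallyl groups end up trans, as the trans-decalin requires. The step needs γ-selectivity in the silane (secured by the SE2' mechanism), conjugate rather than carbonyl addition (secured by silylium activation and the hindered tertiary nucleophilic carbon), and C-allylation without enolate equilibration (lithium counter-ion, DMPU, excess 3 at low temperature).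

Step 2
Reactants: 6 (2S,3S)-2-allyl-2-methyl-3-(2-methylbut-3-en-2-yl)cyclohexan-1-one
Product: 8 (4aS,8aS)-5,5,8a-trimethyloctahydronaphthalen-1(2H)-one, via octalone 7 (not isolated)
Conditions: second-generation Grubbs catalyst, (H2IMes)(PCy3)Cl2Ru=CHPh (3 mol%), CH2Cl2, 40 °C; then solvent exchange, Pd/C, H2 (1 atm), EtOAc, rt
Reagents that add atoms: none
Why: Ring-closing olefin metathesis of the two monosubstituted alkenes closes ring A as a cyclohexene with loss of ethene; the trans arrangement of the two arms from step 1 lets both be equatorial, so the bicycle forms trans-fused. Heterogeneous catalytic hydrogenation then saturates the only alkene without touching the hindered ketone; no stereocentre is formed or put at risk.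

Step 3
Reactants: 8 (4aS,8aS)-5,5,8a-trimethyloctahydronaphthalen-1(2H)-one
Product: 10 (4aS,8aS)-2,5,5,8a-tetramethyloctahydronaphthalen-1(2H)-one (both C2 epimers), via lithium enolate 9 (not isolated)
Conditions: LDA, THF, −78 °C; MeI, −78 → 0 °C
Reagents that add atoms: iodomethane, CI
Why: Enolate alkylation; C8 of the target is the only enolisable position because C10 is quaternary, so deprotonation and methylation are regiospecific. The configuration of the new centre is irrelevant because it becomes sp2 in step 4.

Step 4
Reactants: 10 (4aS,8aS)-2,5,5,8a-tetramethyloctahydronaphthalen-1(2H)-one (both C2 epimers)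
Product: 12 (4aS,8aS)-2,5,5,8a-tetramethyl-3,4,4a,5,6,7,8,8a-octahydronaphthalen-1-yl trifluoromethanesulfonate, via potassium enolate 11 (not isolated)
Conditions: KHMDS, THF, −78 → 0 °C; PhNTf2, −78 °C → rt
Reagents that add atoms: N-phenylbis(trifluoromethanesulfonimide), O=S(=O)(N(c1ccccc1)S(=O)(=O)C(F)(F)F)C(F)(F)F
Why: Enol triflate formation; the only enolate that 10 can give is the tetrasubstituted C8=C9 enolate, and O-sulfonylation fixes the ring B alkene of the target and converts C9 into a cross-coupling site.

Step 5
Reactants: 12 (4aS,8aS)-2,5,5,8a-tetramethyl-3,4,4a,5,6,7,8,8a-octahydronaphthalen-1-yl trifluoromethanesulfonate; 13 (4-ethoxy-4-oxobutyl)zinc bromide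
Product: 14 ethyl 4-[(4aS,8aS)-2,5,5,8a-tetramethyl-3,4,4a,5,6,7,8,8a-octahydronaphthalen-1-yl]butanoate
Conditions: Pd(OAc)2 (5 mol%), SPhos (10 mol%), THF/NMP, 60 °C
Reagents that add atoms: none
Why: Negishi cross-coupling of an alkenyl triflate with a primary alkylzinc halide: oxidative addition to zerovalent palladium, transmetalation and reductive elimination form C9–C11 without moving the alkene. The bulky electron-rich biaryl phosphine favours reductive elimination over β-hydride elimination, and the organozinc tolerates its own ester.

Step 6
Reactants: 14 ethyl 4-[(4aS,8aS)-2,5,5,8a-tetramethyl-3,4,4a,5,6,7,8,8a-octahydronaphthalen-1-yl]butanoate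
Product: 16 ethyl 2-bromo-4-[(4aS,8aS)-2,5,5,8a-tetramethyl-3,4,4a,5,6,7,8,8a-octahydronaphthalen-1-yl]butanoate (both C2 epimers), via lithium ester enolate 15 (not isolated)
Conditions: LDA, THF, −78 °C; enolate added to CBr4, THF, −78 °C
Reagents that add atoms: tetrabromomethane, BrC(Br)(Br)Br
Why: α-Bromination of an ester enolate by bromine transfer from CBr4; inverse addition limits proton exchange with the more acidic product, and CBr4 does not attack the electron-rich tetrasubstituted alkene. The new centre is removed in step 7.

Step 7
Reactants: 16 ethyl 2-bromo-4-[(4aS,8aS)-2,5,5,8a-tetramethyl-3,4,4a,5,6,7,8,8a-octahydronaphthalen-1-yl]butanoate (both C2 epimers)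
Product: 18 ethyl 4-[(4aS,8aS)-2,5,5,8a-tetramethyl-3,4,4a,5,6,7,8,8a-octahydronaphthalen-1-yl]-2-(triphenyl-λ5-phosphanylidene)butanoate, via phosphonium bromide 17 (not isolated)
Conditions: PPh3, toluene, 90 °C; then aq. NaOH, CH2Cl2, rt
Reagents that add atoms: triphenylphosphine, c1ccc(cc1)P(c1ccccc1)c1ccccc1
Why: SN2 displacement of the α-bromide by the phosphine gives the phosphonium salt, whose acidic α-proton is removed by hydroxide to give the ester-stabilised ylide; this is the standard preparation of 2-alkyl-2-(triphenylphosphoranylidene)acetates.

Step 8
Reactants: 19 prop-2-yn-1-ol; 20 tributylstannane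
Product: 21 (E)-3-(tributylstannyl)prop-2-en-1-ol
Conditions: AIBN (cat.), neat, 80 °C
Reagents that add atoms: none
Why: Free-radical hydrostannation of a terminal alkyne; the stannyl radical adds to the terminal carbon, and reversible addition–elimination equilibrates the adduct towards the E isomer, which is separated from minor isomers by chromatography.

Step 9
Reactants: 21 (E)-3-(tributylstannyl)prop-2-en-1-ol
Product: 22 (E)-3-(tributylstannyl)prop-2-enal
Conditions: MnO2, CH2Cl2, rt
Reagents that add atoms: none
Why: Selective oxidation of an allylic alcohol by activated MnO2, which leaves the carbon–tin bond and the alkene geometry untouched.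

Step 10
Reactants: 18 ethyl 4-[(4aS,8aS)-2,5,5,8a-tetramethyl-3,4,4a,5,6,7,8,8a-octahydronaphthalen-1-yl]-2-(triphenyl-λ5-phosphanylidene)butanoate; 22 (E)-3-(tributylstannyl)prop-2-enal
Product: 23 ethyl (2E,4E)-2-{2-[(4aS,8aS)-2,5,5,8a-tetramethyl-3,4,4a,5,6,7,8,8a-octahydronaphthalen-1-yl]ethyl}-5-(tributylstannyl)penta-2,4-dienoate
Conditions: CH2Cl2, rt → 40 °C
Reagents that add atoms: none
Why: Wittig olefination with an α-substituted, ester-stabilised ylide; its late, product-like transition state places the ester trans to the aldehyde residue, which is the 13E geometry of the target (ester, later hydroxymethyl, cis to H-14). The 15E alkene is carried in unchanged from 22.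

Step 11
Reactants: 23 ethyl (2E,4E)-2-{2-[(4aS,8aS)-2,5,5,8a-tetramethyl-3,4,4a,5,6,7,8,8a-octahydronaphthalen-1-yl]ethyl}-5-(tributylstannyl)penta-2,4-dienoate
Product: 24 (2E,4E)-2-{2-[(4aS,8aS)-2,5,5,8a-tetramethyl-3,4,4a,5,6,7,8,8a-octahydronaphthalen-1-yl]ethyl}-5-(tributylstannyl)penta-2,4-dien-1-ol
Conditions: DIBAL-H, CH2Cl2, −78 °C; aq. potassium sodium tartrate
Reagents that add atoms: none
Why: 1,2-Reduction of a conjugated ester to the primary allylic alcohol by diisobutylaluminium hydride, without conjugate reduction or loss of tin; it is done before the butenolide is present, so no lactone competes for the hydride.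

Step 12
Reactants: 24 (2E,4E)-2-{2-[(4aS,8aS)-2,5,5,8a-tetramethyl-3,4,4a,5,6,7,8,8a-octahydronaphthalen-1-yl]ethyl}-5-(tributylstannyl)penta-2,4-dien-1-ol; 25 4-bromofuran-2(5H)-one
Product: 26 4-[(1E,3E)-4-(hydroxymethyl)-6-[(4aS,8aS)-2,5,5,8a-tetramethyl-3,4,4a,5,6,7,8,8a-octahydronaphthalen-1-yl]hexa-1,3-dien-1-yl]furan-2(5H)-one
Conditions: Pd2(dba)3 (2.5 mol%), AsPh3 (20 mol%), NMP, rt, dark
Reagents that add atoms: none
Why: Stille cross-coupling: oxidative addition of the electron-poor alkenyl bromide to zerovalent palladium, tin-to-palladium transmetalation of the dienylstannane with retention of geometry, and reductive elimination form the C16–butenolide bond. The neutral conditions tolerate the free allylic alcohol and the base-sensitive lactone.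

## Compound list

1 | 2-methylcyclohex-2-en-1-one | CC1=CCCCC1=O | starting material
2 | trimethyl(3-methylbut-2-en-1-yl)silane | CC(C)=CC[Si](C)(C)C | starting material
3 | allyl bromide (3-bromoprop-1-ene) | C=CCBr | starting material
4 | trimethyl{[(3S)-2-methyl-3-(2-methylbut-3-en-2-yl)cyclohex-1-en-1-yl]oxy}silane | C[Si](C)(C)OC1=C(C)[C@H](C(C)(C)C=C)CCC1 | intermediate
5 | lithium (3S)-2-methyl-3-(2-methylbut-3-en-2-yl)cyclohex-1-en-1-olate | [Li]OC1=C(C)[C@H](C(C)(C)C=C)CCC1 | intermediate
6 | (2S,3S)-2-allyl-2-methyl-3-(2-methylbut-3-en-2-yl)cyclohexan-1-one | O=C1[C@@](C)(CC=C)[C@H](C(C)(C)C=C)CCC1 | intermediate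
7 | (4aS,8aS)-5,5,8a-trimethyl-3,4,4a,5,8,8a-hexahydronaphthalen-1(2H)-one | O=C1[C@@](C)(CC=CC2(C)C)[C@H]2CCC1 | intermediate
8 | (4aS,8aS)-5,5,8a-trimethyloctahydronaphthalen-1(2H)-one | O=C1[C@@](C)(CCCC2(C)C)[C@H]2CCC1 | intermediate
9 | lithium (4aS,8aS)-5,5,8a-trimethyl-3,4,4a,5,6,7,8,8a-octahydronaphthalen-1-olate | [Li]OC=1[C@@](C)(CCCC2(C)C)[C@H]2CCC=1 | intermediate
10 | (4aS,8aS)-2,5,5,8a-tetramethyloctahydronaphthalen-1(2H)-one, both C2 epimers | O=C1[C@@](C)(CCCC2(C)C)[C@H]2CCC1C | intermediate
11 | potassium (4aS,8aS)-2,5,5,8a-tetramethyl-3,4,4a,5,6,7,8,8a-octahydronaphthalen-1-olate | [K]OC=1[C@@](C)(CCCC2(C)C)[C@H]2CCC=1C | intermediate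
12 | (4aS,8aS)-2,5,5,8a-tetramethyl-3,4,4a,5,6,7,8,8a-octahydronaphthalen-1-yl trifluoromethanesulfonate | FC(F)(F)S(=O)(=O)OC=1[C@@](C)(CCCC2(C)C)[C@H]2CCC=1C | intermediate
13 | (4-ethoxy-4-oxobutyl)zinc bromide | CCOC(=O)CCC[Zn]Br | starting material
14 | ethyl 4-[(4aS,8aS)-2,5,5,8a-tetramethyl-3,4,4a,5,6,7,8,8a-octahydronaphthalen-1-yl]butanoate | CCOC(=O)CCCC=1[C@@](C)(CCCC2(C)C)[C@H]2CCC=1C | intermediate
15 | lithium 1-ethoxy-4-[(4aS,8aS)-2,5,5,8a-tetramethyl-3,4,4a,5,6,7,8,8a-octahydronaphthalen-1-yl]but-1-en-1-olate | CCOC(O[Li])=CCCC=1[C@@](C)(CCCC2(C)C)[C@H]2CCC=1C | intermediate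
16 | ethyl 2-bromo-4-[(4aS,8aS)-2,5,5,8a-tetramethyl-3,4,4a,5,6,7,8,8a-octahydronaphthalen-1-yl]butanoate, both C2 epimers | CCOC(=O)C(Br)CCC=1[C@@](C)(CCCC2(C)C)[C@H]2CCC=1C | intermediate
17 | {1-ethoxy-1-oxo-4-[(4aS,8aS)-2,5,5,8a-tetramethyl-3,4,4a,5,6,7,8,8a-octahydronaphthalen-1-yl]butan-2-yl}triphenylphosphonium bromide | CCOC(=O)C(CCC=1[C@@](C)(CCCC2(C)C)[C@H]2CCC=1C)[P+](c1ccccc1)(c1ccccc1)c1ccccc1.[Br-] | intermediate
18 | ethyl 4-[(4aS,8aS)-2,5,5,8a-tetramethyl-3,4,4a,5,6,7,8,8a-octahydronaphthalen-1-yl]-2-(triphenyl-λ5-phosphanylidene)butanoate | CCOC(=O)C(CCC=1[C@@](C)(CCCC2(C)C)[C@H]2CCC=1C)=P(c1ccccc1)(c1ccccc1)c1ccccc1 | intermediate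
19 | prop-2-yn-1-ol | C#CCO | starting material
20 | tributylstannane | CCCC[SnH](CCCC)CCCC | starting material
21 | (E)-3-(tributylstannyl)prop-2-en-1-ol | OC/C=C/[Sn](CCCC)(CCCC)CCCC | intermediate
22 | (E)-3-(tributylstannyl)prop-2-enal | O=C/C=C/[Sn](CCCC)(CCCC)CCCC | intermediate
23 | ethyl (2E,4E)-2-{2-[(4aS,8aS)-2,5,5,8a-tetramethyl-3,4,4a,5,6,7,8,8a-octahydronaphthalen-1-yl]ethyl}-5-(tributylstannyl)penta-2,4-dienoate | CCOC(=O)/C(CCC=1[C@@](C)(CCCC2(C)C)[C@H]2CCC=1C)=C/C=C/[Sn](CCCC)(CCCC)CCCC | intermediate
24 | (2E,4E)-2-{2-[(4aS,8aS)-2,5,5,8a-tetramethyl-3,4,4a,5,6,7,8,8a-octahydronaphthalen-1-yl]ethyl}-5-(tributylstannyl)penta-2,4-dien-1-ol | OC/C(CCC=1[C@@](C)(CCCC2(C)C)[C@H]2CCC=1C)=C/C=C/[Sn](CCCC)(CCCC)CCCC | intermediate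
25 | 4-bromofuran-2(5H)-one | BrC1=CC(=O)OC1 | starting material
26 | 4-[(1E,3E)-4-(hydroxymethyl)-6-[(4aS,8aS)-2,5,5,8a-tetramethyl-3,4,4a,5,6,7,8,8a-octahydronaphthalen-1-yl]hexa-1,3-dien-1-yl]furan-2(5H)-one | CC1=C(CC/C(=C\C=C\C2=CC(=O)OC2)CO)[C@@]2(C)CCCC(C)(C)[C@@H]2CC1 | target

## Step count and least certain steps

Total: 12 steps. Longest linear sequence: 10 steps (steps 1–7 and 10–12; steps 8 and 9 are a two-step branch to aldehyde 22).

**Step 1 (key step, proposed new method).**
- What may go wrong: activation of the α-methyl enone may be too weak, since its silyloxyallyl cation is more hindered and less electrophilic than that of cyclohexenone, so protodesilylation of 2 could outrun conjugate addition. Facial discrimination may be low because the β-carbon has no substituent for the chiral anion to hold. In the second stage, proton transfer between product and enolate could lead to allylation at the wrong α-carbon or twice.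
- Fallback (known chemistry; sets out from 1, 2 and 3, returns at 8): 1 and 2 are combined with stoichiometric TiCl4 (CH2Cl2, −78 °C, classical Hosomi–Sakurai conjugate addition) to give racemic 2-methyl-3-(2-methylbut-3-en-2-yl)cyclohexan-1-one F1. Equilibrating silylation (Me3SiCl, NaI, Et3N, MeCN) converts it into the racemic, more substituted silyl enol ether F2. MeLi releases the racemic lithium enolate F3, which 3 allylates to the racemic trans allyl ketone F4. The conditions of step 2 give the racemic octalone F5 and then the racemic decalone F6. F6 is resolved by preparative chromatography on a polysaccharide-based chiral stationary phase to give 8.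

**Step 5 (Negishi coupling).**
- What may go wrong: transmetalation at the neopentyl, tetrasubstituted alkenylpalladium centre may be slow, so reduction or hydrolysis of the triflate and β-hydride elimination of the alkyl group could take over.
- Fallback (sets out from 10, returns at 14): the C9–C11 bond is made by carbonyl addition instead of cross-coupling. Vinylmagnesium bromide with anhydrous CeCl3 adds to 10 to give the tertiary allylic alcohol (4aS,8aS)-1-ethenyl-2,5,5,8a-tetramethyldecahydronaphthalen-1-ol F7. A Johnson–Claisen rearrangement with triethyl orthoacetate and a trace of propanoic acid moves the two-carbon ester unit to the vinyl terminus and gives ethyl 4-[(4aS,8aS)-2,5,5,8a-tetramethyloctahydronaphthalen-1(2H)-ylidene]butanoate F8. p-Toluenesulfonic acid in toluene then shifts the exocyclic C9=C11 alkene into the ring, to the more substituted and less strained C8=C9 position, which gives 14.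

**Step 7 (phosphorane formation).**
- What may go wrong: SN2 attack at the secondary α-carbon may be slow, so halophilic attack of the phosphine on bromine (returning 14 after work-up) or loss of HBr could compete.
- Fallback (sets out from 14, returns at 23): an aldol–elimination sequence replaces bromination, phosphorane formation and Wittig reaction. The lithium enolate 15 is added to 22 to give the β-hydroxy ester ethyl (4E)-3-hydroxy-2-{2-[(4aS,8aS)-2,5,5,8a-tetramethyl-3,4,4a,5,6,7,8,8a-octahydronaphthalen-1-yl]ethyl}-5-(tributylstannyl)pent-4-enoate F9. Methanesulfonyl chloride and Et3N give its methanesulfonate F10. 1,8-Diazabicyclo[5.4.0]undec-7-ene eliminates F10 by an E1cB process to the conjugated ester, and the 2E isomer 23 is separated from any 2Z isomer.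

**Step 12 (Stille coupling).**
- What may go wrong: protodestannylation or homocoupling of the dienylstannane may occur if transmetalation is slow, and the butenolide or the triene may decompose or isomerise during a long reaction.
- Fallback (sets out from 24 and 25, returns at 26): the polarity of the coupling is reversed. Iodine in CH2Cl2 at 0 °C converts 24 by ipso-iododestannylation into (2E,4E)-5-iodo-2-{2-[(4aS,8aS)-2,5,5,8a-tetramethyl-3,4,4a,5,6,7,8,8a-octahydronaphthalen-1-yl]ethyl}penta-2,4-dien-1-ol F11. 25 is stannylated with hexabutylditin and Pd(PPh3)4 to 4-(tributylstannyl)furan-2(5H)-one F12. Coupling of F11 with F12 (Pd2(dba)3, AsPh3, CuI, NMP) gives 26; the alkenyl iodide adds rapidly to zerovalent palladium and the stannane is a simple, unhindered alkenyltin.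

## Further compounds

F1 | step 1 | racemic 2-methyl-3-(2-methylbut-3-en-2-yl)cyclohexan-1-one, C2 epimers | CC1C(C(C)(C)C=C)CCCC1=O
F2 | step 1 | racemic trimethyl{[2-methyl-3-(2-methylbut-3-en-2-yl)cyclohex-1-en-1-yl]oxy}silane | C[Si](C)(C)OC1=C(C)C(C(C)(C)C=C)CCC1
F3 | step 1 | racemic lithium 2-methyl-3-(2-methylbut-3-en-2-yl)cyclohex-1-en-1-olate | [Li]OC1=C(C)C(C(C)(C)C=C)CCC1
F4 | step 1 | racemic (2RS,3RS)-2-allyl-2-methyl-3-(2-methylbut-3-en-2-yl)cyclohexan-1-one | O=C1[C@@](C)(CC=C)[C@H](C(C)(C)C=C)CCC1.O=C1[C@](C)(CC=C)[C@@H](C(C)(C)C=C)CCC1
F5 | step 1 | racemic (4aRS,8aRS)-5,5,8a-trimethyl-3,4,4a,5,8,8a-hexahydronaphthalen-1(2H)-one | O=C1[C@@](C)(CC=CC2(C)C)[C@H]2CCC1.O=C1[C@](C)(CC=CC2(C)C)[C@@H]2CCC1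
F6 | step 1 | racemic (4aRS,8aRS)-5,5,8a-trimethyloctahydronaphthalen-1(2H)-one | O=C1[C@@](C)(CCCC2(C)C)[C@H]2CCC1.O=C1[C@](C)(CCCC2(C)C)[C@@H]2CCC1
F7 | step 5 | (4aS,8aS)-1-ethenyl-2,5,5,8a-tetramethyldecahydronaphthalen-1-ol, C1 and C2 epimers | C=CC1(O)[C@@](C)(CCCC2(C)C)[C@H]2CCC1C
F8 | step 5 | ethyl 4-[(4aS,8aS)-2,5,5,8a-tetramethyloctahydronaphthalen-1(2H)-ylidene]butanoate, alkene and C2 isomers | CCOC(=O)CCC=C1[C@@](C)(CCCC2(C)C)[C@H]2CCC1C
F9 | step 7 | ethyl (4E)-3-hydroxy-2-{2-[(4aS,8aS)-2,5,5,8a-tetramethyl-3,4,4a,5,6,7,8,8a-octahydronaphthalen-1-yl]ethyl}-5-(tributylstannyl)pent-4-enoate, diastereomers | CCOC(=O)C(CCC=1[C@@](C)(CCCC2(C)C)[C@H]2CCC=1C)C(O)/C=C/[Sn](CCCC)(CCCC)CCCC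
F10 | step 7 | ethyl (4E)-3-[(methanesulfonyl)oxy]-2-{2-[(4aS,8aS)-2,5,5,8a-tetramethyl-3,4,4a,5,6,7,8,8a-octahydronaphthalen-1-yl]ethyl}-5-(tributylstannyl)pent-4-enoate, diastereomers | CCOC(=O)C(CCC=1[C@@](C)(CCCC2(C)C)[C@H]2CCC=1C)C(OS(C)(=O)=O)/C=C/[Sn](CCCC)(CCCC)CCCC
F11 | step 12 | (2E,4E)-5-iodo-2-{2-[(4aS,8aS)-2,5,5,8a-tetramethyl-3,4,4a,5,6,7,8,8a-octahydronaphthalen-1-yl]ethyl}penta-2,4-dien-1-ol | OC/C(CCC=1[C@@](C)(CCCC2(C)C)[C@H]2CCC=1C)=C/C=C/I
F12 | step 12 | 4-(tributylstannyl)furan-2(5H)-one | CCCC[Sn](CCCC)(CCCC)C1=CC(=O)OC1
A1 | alternative 1 | (S)-α-ionone, (3E)-4-[(1S)-2,6,6-trimethylcyclohex-2-en-1-yl]but-3-en-2-one | CC(=O)/C=C/[C@@H]1C(C)=CCCC1(C)C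
A2 | alternative 1 | 4-[(1S,2S)-2-{4-[(tert-butyldiphenylsilyl)oxy]but-1-yn-1-yl}-2,6,6-trimethylcyclohexyl]butan-2-one | CC(=O)CC[C@H]1C(C)(C)CCC[C@]1(C)C#CCCO[Si](c1ccccc1)(c1ccccc1)C(C)(C)C
A3 | alternative 1 | 3-[(tert-butyldiphenylsilyl)oxy]-1-[(4aS,8aS)-2,5,5,8a-tetramethyl-3,4,4a,5,6,7,8,8a-octahydronaphthalen-1-yl]propan-1-one | CC1=C(C(=O)CCO[Si](c2ccccc2)(c2ccccc2)C(C)(C)C)[C@@]2(C)CCCC(C)(C)[C@@H]2CC1
A4 | alternative 2 | (5E,9E)-farnesylacetone, (5E,9E)-6,10,14-trimethylpentadeca-5,9,13-trien-2-one | CC(=O)CC/C=C(\C)CC/C=C(\C)CCC=C(C)C
A5 | alternative 2 | sclareol oxide (8α,13-epoxy-14,15-dinorlabd-12-ene) | C[C@@]14OC(C)=CC[C@@H]4[C@@]2(C)CCCC(C)(C)[C@@H]2CC1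
A6 | alternative 3 | (4aS,8aS)-1-(2-bromoethyl)-2,5,5,8a-tetramethyl-3,4,4a,5,6,7,8,8a-octahydronaphthalene | CC1=C(CCBr)[C@@]2(C)CCCC(C)(C)[C@@H]2CC1
A7 | alternative 3 | tert-butyldimethyl(prop-2-yn-1-yloxy)silane | C#CCO[Si](C)(C)C(C)(C)C
A8 | alternative 3 | 4-[(E)-2-iodoethenyl]furan-2(5H)-one | I/C=C/C1=CC(=O)OC1
A9 | alternative 3 | tert-butyldimethylsilyl ether of the target, 4-[(1E,3E)-4-{[(tert-butyldimethylsilyl)oxy]methyl}-6-[(4aS,8aS)-2,5,5,8a-tetramethyl-3,4,4a,5,6,7,8,8a-octahydronaphthalen-1-yl]hexa-1,3-dien-1-yl]furan-2(5H)-one | CC1=C(CC/C(=C\C=C\C2=CC(=O)OC2)CO[Si](C)(C)C(C)(C)C)[C@@]2(C)CCCC(C)(C)[C@@H]2CC1
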